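At early times in larch, starting material has two exits, capture by partner on the way to target and loss with second reagent to side product, and their rates stand at 0.982 to one.

| flask | starting material | partner | second reagent | time | remark |
|---|---|---|---|---|---|
| larch | 47 mM | 56.4 mM | 94.0 mM | 30 min | everything together in a closed stirred flask, run for 30 min |
| maple | 47 mM | 56.4 mM (fed, over 24.0 min) | 94.0 mM | 30 min | a stirred flask in which partner is dosed at a steady rate over 24.0 min without added volume, worked up at 30 min |
| ash | 47 mM | 56.4 mM | 94.0 mM |  | one stirred flow tank at steady state, fed with the mixture as stated, mean residence time 30 min |
| oak | 47 mM (fed, over 24.0 min) | 56.4 mM | 94.0 mM | 30 min | a stirred flask in which starting material is dosed at a steady rate over 24.0 min without added volume, worked up at 30 min |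

    2 partner → self-condensation product (k1 = 0.024 M⁻¹ s⁻¹)
    starting material + partner → intermediate (k2 = 0.018 M⁻¹ s⁻¹)
    second reagent + intermediate → target (k3 = 0.026 M⁻¹ s⁻¹)
    starting material + second reagent → side product (k4 = 0.011 M⁻¹ s⁻¹)

- the set-up with the highest share of target in all that became target or side product, at the outlet or at the end ("none" if the first two lie within 2 percentage points) (larch / maple / ash / oak / none)
- share of target in all that became target or side product, at the outlet or at the end, larch
- share of target in all that became target or side product, at the outlet or at the end, maple
- share of target in all that became target or side product, at the outlet or at the end, ash
- share of target in all that became target or side product, at the outlet or at the end, oak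

- a step written with two of one species runs at k times the square of its concentration and takes two of it each time
- the stated concentrations are those of everything mixed, before any reaction; amounts are the same in each set-up
- the feed brings no volume worth counting
- run time (larch): 30 min

Call kc the constant of capture, ks that of self-condensation and kd that of side-product formation. The early split does not last: in larch, self-condensation first uses partner 3.20 times as fast as capture does. So we keep self-condensation alone in partner's balance and hold second reagent at its charge. Starting material then lives τ = 1/(kd[second reagent]) = 16.1 min against side product, and we integrate capture over that window:

[partner] = [partner]start / (1 + 2·ks·[partner]start·t)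

W = (kc/2ks)·ln(1 + 2·ks·[partner]start·τ) = 0.482

share = W/(W + 1) = 32.5%

This W, the partner exposure, is the integrated capture rate that a parcel of starting material meets in one lifetime against second reagent.

Now we turn the settings. Dosing partner, as in maple, runs past the window, and in that balance [partner] climbs as a hyperbolic tangent, so:

W = (kc/2ks)·ln cosh(u), u = τ·sqrt(2·ks·feed rate) = 1.33

That gives W = 0.263 and a share of 20.8%.

For the tank, ash, we reckon partner at one level, 20.4 mM from the quadratic balance, so W = kc[partner]τ = 0.355 and the share is 26.2%.

Dosing starting material, as in oak, sends a mid-feed parcel into partner that has aged for half of 24.0 min. The logarithm's difference across its window gives W = 0.238 and a share of 19.2%.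

The forecast also names larch, with 30.5%, 18.5%, 25.5% and 19% for larch, maple, ash and oak, on the ground that “all the partner up front in batch does best”, and for maple it stands lower than our figure.

The flasks give larch as best, with 30.8%, 18.1%, 25.5% and 17.9% in the same order.

In larch at 15.0 min, starting material stood at 31.2% and partner at 22.6% of their charges, and target plus intermediate over side product read 0.582. In larch at 30.0 min, partner stood at 12.8% of its charge, and second reagent was using starting material 4.7 times as fast as partner was. A neighbour like larch but with 23 mM of partner has by our reckoning W = 0.272, below the 0.482 of larch, and a share of 21.4%, and it gave 18.2%.

The constants were drawn at random within sensible limits; the flask was simulated.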